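**Retrosynthetic overview**

1. Target 22 comes from the C1–C2 diol acetonide 19 (acetonide off, C1 tosylate, 3-exo-tet closure). This oxirane is the only ring of the target and is formed last; C2 comes unchanged from the chiral pool.
2. The strategy rests on the acyclic pair C3 (quaternary: CH3, Cl) / C4 (CH–Br) next to the oxirane carbon C2, a neopentyl secondary bromide beside a tertiary chloride. Both C–halogen bonds are made from bromohydrin 16 (C3–Br, C4–OH) by triflation, bromine 1,2-shift and chloride capture at C3, with inversion at both centres.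
3. 16 comes from cis-epoxide 15 (HBr at C3), and 15 from Z-alkene 14; this C3–C4 oxirane is transient, formed and opened before the key step.
4. The C6(Cl)–C7(Br)(CH3)–C8H2Cl triad comes from E-allylic alcohol 10 by titanium-catalysed enantioselective anti-dichlorination (11), then a chlorine 1,2-shift from C7 to C8 with bromide capture at C7.
5. The skeleton comes from a Z-selective Wittig reaction of α-alkoxy ketone 7 (C1–C3 and the C3 methyl, from glycerate ester 5) with the ylide of salt 4 (C4–C8, from bromide 1). The dioxolane ring is carried from 5.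

Key step: step 12

Assumptions: locants C1–C8 run from the oxirane CH2 (C1) to CH2Cl (C8), and the target is (2S,3R,4R,6S,7S). The descriptor of the dioxolane carbon changes between S and R along the route only through CIP ranking; its spatial arrangement never changes. Both antipodes of the Schiff-base ligand (step 8) and of the fructose-type ketone (step 10) are taken to be accessible.

**Route**

Step 1
Reactants: 1 5-bromo-2-methylpent-2-ene
Product: 2 (E)-5-bromo-2-methylpent-2-en-1-ol
Conditions: SeO2 (cat.), t-BuOOH, CH2Cl2, 0 °C → rt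
Reagents that add atoms: tert-butyl hydroperoxide, CC(C)(C)OO; selenium dioxide, O=[Se]=O
Why: Riley allylic oxidation (ene reaction, then [2,3]-shift) of a gem-dimethyl trisubstituted alkene attacks the E-methyl group, so the E allylic alcohol should form with the remote primary bromide untouched.

Step 2
Reactants: 2 (E)-5-bromo-2-methylpent-2-en-1-ol
Product: 3 {[(E)-5-bromo-2-methylpent-2-en-1-yl]oxy}(tert-butyl)dimethylsilane
Conditions: TBSCl, imidazole, DMF, 0 °C → rt
Reagents that add atoms: tert-butyldimethylsilyl chloride, CC(C)(C)[Si](C)(C)Cl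
Why: Standard silylation masks the allylic hydroxyl for the phosphonium and ylide chemistry.

Step 3
Reactants: 3 {[(E)-5-bromo-2-methylpent-2-en-1-yl]oxy}(tert-butyl)dimethylsilane
Product: 4 [(E)-5-{[tert-butyl(dimethyl)silyl]oxy}-4-methylpent-3-en-1-yl]triphenylphosphonium bromide
Conditions: PPh3, MeCN, reflux
Reagents that add atoms: triphenylphosphine, c1ccc(cc1)P(c1ccccc1)c1ccccc1
Why: SN2 quaternisation of the phosphine by the primary homoallylic bromide gives the Wittig salt.

Step 4
Reactants: 5 methyl (S)-2,2-dimethyl-1,3-dioxolane-4-carboxylate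
Product: 6 (S)-N-methoxy-N,2,2-trimethyl-1,3-dioxolane-4-carboxamide
Conditions: MeNH(OMe)·HCl, i-PrMgCl, THF, −20 → 0 °C
Reagents that add atoms: N,O-dimethylhydroxylamine hydrochloride, CNOC.Cl
Why: Acyl substitution by the magnesium amide gives the Weinreb amide below 0 °C, where the α-alkoxy stereocentre does not epimerise.

Step 5
Reactants: 6 (S)-N-methoxy-N,2,2-trimethyl-1,3-dioxolane-4-carboxamide
Product: 7 1-[(S)-2,2-dimethyl-1,3-dioxolan-4-yl]ethan-1-one
Conditions: MeMgBr, THF, −78 → 0 °C
Reagents that add atoms: methylmagnesium bromide, C[Mg]Br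
Why: In the Weinreb ketone synthesis the chelated tetrahedral adduct stops at mono-addition and releases the methyl ketone on work-up, so C2 is taken over from the chiral pool.

Step 6
Reactants: 4 [(E)-5-{[tert-butyl(dimethyl)silyl]oxy}-4-methylpent-3-en-1-yl]triphenylphosphonium bromide; 7 1-[(S)-2,2-dimethyl-1,3-dioxolan-4-yl]ethan-1-one
Product: 9 (R)-4-[(2Z,5E)-7-{[tert-butyl(dimethyl)silyl]oxy}-6-methylhepta-2,5-dien-2-yl]-2,2-dimethyl-1,3-dioxolane, via phosphonium ylide 8 (not isolated)
Conditions: KN(SiMe3)2, THF, −78 → 0 °C; then 7, −78 °C → rt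
Reagents that add atoms: none
Why: The Wittig olefination of an α-alkoxy ketone with a salt-free non-stabilised ylide is Z-selective, placing the alkoxy-bearing carbon C2 cis to the ylide chain C5, and it leaves the E C6=C7 bond and C2 untouched.

Step 7
Reactants: 9 (R)-4-[(2Z,5E)-7-{[tert-butyl(dimethyl)silyl]oxy}-6-methylhepta-2,5-dien-2-yl]-2,2-dimethyl-1,3-dioxolane
Product: 10 (2E,5Z)-6-[(R)-2,2-dimethyl-1,3-dioxolan-4-yl]-2-methylhepta-2,5-dien-1-ol
Conditions: Bu4NF, THF, 0 °C
Reagents that add atoms: none
Why: Fluoride-induced desilylation frees the allylic hydroxyl that is needed to bind titanium in the next step.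

Step 8
Reactants: 10 (2E,5Z)-6-[(R)-2,2-dimethyl-1,3-dioxolan-4-yl]-2-methylhepta-2,5-dien-1-ol
Product: 11 (2R,3S,5Z)-2,3-dichloro-6-[(R)-2,2-dimethyl-1,3-dioxolan-4-yl]-2-methylhept-5-en-1-ol
Conditions: t-BuOCl, ClTi(Oi-Pr)3, chiral tridentate Schiff-base ligand (salicylaldimine of a tert-leucine-derived 1,1-diaryl amino alcohol, 20 mol %, antipode for 2R,3S), hexanes, −20 °C
Reagents that add atoms: tert-butyl hypochlorite, CC(C)(C)OCl; chlorotitanium triisopropoxide, CC(C)O[Ti](Cl)(OC(C)C)OC(C)C
Why: The titanium-alkoxide-directed catalytic enantioselective dichlorination of allylic alcohols is confined to the C6=C7 bond by the bound hydroxyl and adds anti across the E alkene, the ligand antipode fixing C6 as S and C7 as R; with two chlorines the regiochemistry of chloronium opening does not matter.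

Step 9
Reactants: 11 (2R,3S,5Z)-2,3-dichloro-6-[(R)-2,2-dimethyl-1,3-dioxolan-4-yl]-2-methylhept-5-en-1-ol
Product: 14 (R)-4-[(2Z,5S,6S)-6-bromo-5,7-dichloro-6-methylhept-2-en-2-yl]-2,2-dimethyl-1,3-dioxolane, via primary triflate 12 (not isolated), via chloriranium triflate 13 (not isolated)
Conditions: Tf2O, 2,6-di-tert-butyl-4-methylpyridine, CH2Cl2, −78 °C; then Bu4NBr, −78 → 0 °C
Reagents that add atoms: tetrabutylammonium bromide, CCCC[N+](CCCC)(CCCC)CCCC.[Br-]
Why: Proposed new method: the neopentyl primary triflate 12 resists direct displacement, so the anti-periplanar tertiary chlorine on C7 is expected to expel triflate (3-exo-tet) to give chloriranium ion 13, which bromide opens at the tertiary C7 anti to the bridging chlorine, moving chlorine to C8 and placing bromine on C7 with inversion while C6 is untouched; the closest known reaction types are the 1,2-chlorine shifts seen when β-chloro alcohols are activated for deoxyfluorination, the stereospecific solvolysis of β-chloro sulfonates through chloronium ions, and the bromine version used in step 12.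

Step 10
Reactants: 14 (R)-4-[(2Z,5S,6S)-6-bromo-5,7-dichloro-6-methylhept-2-en-2-yl]-2,2-dimethyl-1,3-dioxolane
Product: 15 (S)-4-{(2S,3S)-3-[(2S,3S)-3-bromo-2,4-dichloro-3-methylbutyl]-2-methyloxiran-2-yl}-2,2-dimethyl-1,3-dioxolane
Conditions: L-fructose-derived Shi ketone (1,2:4,5-di-O-isopropylidene-β-L-erythro-2,3-hexodiulo-2,6-pyranose, 30 mol %), KHSO5 (Oxone), K2CO3, Bu4NHSO4, MeCN–dimethoxymethane–aq. Na2B4O7 buffer, 0 °C
Reagents that add atoms: potassium peroxymonosulfate, [K+].OOS(=O)(=O)[O-]
Why: The Shi asymmetric epoxidation (chiral dioxirane, spiro transition state) is stereospecific, so the Z alkene gives the cis-oxirane, and this ketone antipode is chosen to deliver oxygen to the face syn to the dioxolane C2–O bond (C3 S, C4 S), a face the substrate alone would not prefer.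

Step 11
Reactants: 15 (S)-4-{(2S,3S)-3-[(2S,3S)-3-bromo-2,4-dichloro-3-methylbutyl]-2-methyloxiran-2-yl}-2,2-dimethyl-1,3-dioxolane
Product: 16 (2R,3S,5S,6S)-2,6-dibromo-5,7-dichloro-2-[(S)-2,2-dimethyl-1,3-dioxolan-4-yl]-6-methylheptan-3-ol
Conditions: HBr (anhydrous, Et2O solution, 1.05 equiv), CH2Cl2, −78 °C
Reagents that add atoms: hydrogen bromide, Br
Why: Protic opening of the trisubstituted oxirane (Markovnikov-type, borderline SN2) should deliver bromide to the tertiary C3 with inversion while the C4–O bond is kept, giving the anti bromohydrin, and the cold anhydrous acid should leave the acetonide intact.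

Step 12
Reactants: 16 (2R,3S,5S,6S)-2,6-dibromo-5,7-dichloro-2-[(S)-2,2-dimethyl-1,3-dioxolan-4-yl]-6-methylheptan-3-ol
Product: 19 (S)-4-[(2R,3R,5S,6S)-3,6-dibromo-2,5,7-trichloro-6-methylheptan-2-yl]-2,2-dimethyl-1,3-dioxolane, via secondary triflate 17 (not isolated), via bromiranium triflate 18 (not isolated)
Conditions: Tf2O, 2,6-di-tert-butyl-4-methylpyridine, CH2Cl2, −78 °C; then Bu4NCl, −78 → −20 °C
Reagents that add atoms: tetrabutylammonium chloride, CCCC[N+](CCCC)(CCCC)CCCC.[Cl-]
Why: The hindered C4 alcohol is triflated at −78 °C; the C3 bromine, anti-periplanar to the C4–OTf bond, displaces triflate from the rear (3-exo-tet) to give the C3–C4 bromonium ion 18, which chloride opens at C3 anti to bromine, so no ring survives. The closest known reaction type is the anchimerically assisted substitution of activated β-bromo alcohols through configurationally defined bromonium ions with capture by an external halide. C4 is set by the backside attack of bromine on the triflate (inversion) and C3 by the anti attack of chloride on the bridged ion (inversion); both follow from the configuration of bromohydrin 16, that is, from cis-epoxide 15. The step needs chloride to attack the tertiary C3 and not C4: the larger positive charge on the fully substituted carbon and the neopentyl character of C4 should secure this, and the absence of any alkene excludes bromonium transfer. Competing 1,4-participation by the C7 bromine is disfavoured because that halogen is deactivated and shielded by the flanking C6 and C8 chlorines, and the dioxolane oxygens could reach C4 only through a four-membered or a bridged bicyclic oxonium ion.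

Step 13
Reactants: 19 (S)-4-[(2R,3R,5S,6S)-3,6-dibromo-2,5,7-trichloro-6-methylheptan-2-yl]-2,2-dimethyl-1,3-dioxolane
Product: 20 (2S,3R,4R,6S,7S)-4,7-dibromo-3,6,8-trichloro-3,7-dimethyloctane-1,2-diol
Conditions: AcOH–H2O (4:1), 40 °C
Reagents that add atoms: none
Why: Acid-catalysed hydrolysis removes the terminal isopropylidene acetal, and the inductively deactivated tertiary halides should not ionise under these conditions.

Step 14
Reactants: 20 (2S,3R,4R,6S,7S)-4,7-dibromo-3,6,8-trichloro-3,7-dimethyloctane-1,2-diol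
Product: 21 (2S,3R,4R,6S,7S)-4,7-dibromo-3,6,8-trichloro-2-hydroxy-3,7-dimethyloctyl 4-methylbenzenesulfonate
Conditions: TsCl, Bu2SnO (cat.), Et3N, CH2Cl2, 0 °C
Reagents that add atoms: 4-toluenesulfonyl chloride, Cc1ccc(cc1)S(Cl)(=O)=O
Why: Tin-acetal-catalysed sulfonylation of a 1,2-diol is selective for the primary hydroxyl, and the secondary C2–OH next to the quaternary C3 is too hindered to compete.

Step 15
Reactants: 21 (2S,3R,4R,6S,7S)-4,7-dibromo-3,6,8-trichloro-2-hydroxy-3,7-dimethyloctyl 4-methylbenzenesulfonate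
Product: 22 (S)-2-[(2R,3R,5S,6S)-3,6-dibromo-2,5,7-trichloro-6-methylheptan-2-yl]oxirane
Conditions: K2CO3, MeOH, 0 °C
Reagents that add atoms: none
Why: Intramolecular Williamson closure (3-exo-tet) of the C2 alkoxide onto the primary tosylate forms the oxirane with the C2–O bond, and so the C2 configuration, retained.

**Compound list**

1 | 5-bromo-2-methylpent-2-ene | CC(C)=CCCBr | starting material
2 | (E)-5-bromo-2-methylpent-2-en-1-ol | OC/C(C)=C/CCBr | intermediate
3 | {[(E)-5-bromo-2-methylpent-2-en-1-yl]oxy}(tert-butyl)dimethylsilane | CC(C)(C)[Si](C)(C)OC/C(C)=C/CCBr | intermediate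
4 | [(E)-5-{[tert-butyl(dimethyl)silyl]oxy}-4-methylpent-3-en-1-yl]triphenylphosphonium bromide | CC(C)(C)[Si](C)(C)OC/C(C)=C/CC[P+](c1ccccc1)(c1ccccc1)c1ccccc1.[Br-] | intermediate
5 | methyl (S)-2,2-dimethyl-1,3-dioxolane-4-carboxylate | COC(=O)[C@@H]1COC(C)(C)O1 | starting material
6 | (S)-N-methoxy-N,2,2-trimethyl-1,3-dioxolane-4-carboxamide | CON(C)C(=O)[C@@H]1COC(C)(C)O1 | intermediate
7 | 1-[(S)-2,2-dimethyl-1,3-dioxolan-4-yl]ethan-1-one | CC(=O)[C@@H]1COC(C)(C)O1 | intermediate
8 | [(E)-5-{[tert-butyl(dimethyl)silyl]oxy}-4-methylpent-3-en-1-ylidene]triphenylphosphorane (ylide of 4, not isolated) | CC(C)(C)[Si](C)(C)OC/C(C)=C/CC=P(c1ccccc1)(c1ccccc1)c1ccccc1 | intermediate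
9 | (R)-4-[(2Z,5E)-7-{[tert-butyl(dimethyl)silyl]oxy}-6-methylhepta-2,5-dien-2-yl]-2,2-dimethyl-1,3-dioxolane | C/C(=C/C/C=C(\C)CO[Si](C)(C)C(C)(C)C)[C@@H]1COC(C)(C)O1 | intermediate
10 | (2E,5Z)-6-[(R)-2,2-dimethyl-1,3-dioxolan-4-yl]-2-methylhepta-2,5-dien-1-ol | C/C(=C/C/C=C(\C)CO)[C@@H]1COC(C)(C)O1 | intermediate
11 | (2R,3S,5Z)-2,3-dichloro-6-[(R)-2,2-dimethyl-1,3-dioxolan-4-yl]-2-methylhept-5-en-1-ol | C/C(=C/C[C@H](Cl)[C@](C)(Cl)CO)[C@@H]1COC(C)(C)O1 | intermediate
12 | C8 trifluoromethanesulfonate of 11, all centres as in 11 (not isolated) | C/C(=C/C[C@H](Cl)[C@](C)(Cl)COS(=O)(=O)C(F)(F)F)[C@@H]1COC(C)(C)O1 | intermediate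
13 | chloriranium ion from 12, chlorine bridging C7 and C8, triflate salt (not isolated) | C/C(=C/C[C@H](Cl)[C@@]1(C)C[Cl+]1)[C@@H]2COC(C)(C)O2.[O-]S(=O)(=O)C(F)(F)F | intermediate
14 | (R)-4-[(2Z,5S,6S)-6-bromo-5,7-dichloro-6-methylhept-2-en-2-yl]-2,2-dimethyl-1,3-dioxolane | C/C(=C/C[C@H](Cl)[C@@](C)(Br)CCl)[C@@H]1COC(C)(C)O1 | intermediate
15 | (S)-4-{(2S,3S)-3-[(2S,3S)-3-bromo-2,4-dichloro-3-methylbutyl]-2-methyloxiran-2-yl}-2,2-dimethyl-1,3-dioxolane | C[C@@]1(O[C@H]1C[C@H](Cl)[C@@](C)(Br)CCl)[C@@H]2COC(C)(C)O2 | intermediate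
16 | (2R,3S,5S,6S)-2,6-dibromo-5,7-dichloro-2-[(S)-2,2-dimethyl-1,3-dioxolan-4-yl]-6-methylheptan-3-ol (key-step precursor) | C[C@@](Br)([C@@H](O)C[C@H](Cl)[C@@](C)(Br)CCl)[C@@H]1COC(C)(C)O1 | intermediate
17 | C4 trifluoromethanesulfonate of 16, all centres arranged as in 16 (not isolated) | C[C@@](Br)([C@@H](OS(=O)(=O)C(F)(F)F)C[C@H](Cl)[C@@](C)(Br)CCl)[C@@H]1COC(C)(C)O1 | intermediate
18 | bromiranium ion from 17, bromine bridging C3 and C4 on the face opposite the former C4–O bond, triflate salt (not isolated) | C[C@]1([Br+][C@@H]1C[C@H](Cl)[C@@](C)(Br)CCl)[C@@H]2COC(C)(C)O2.[O-]S(=O)(=O)C(F)(F)F | intermediate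
19 | (S)-4-[(2R,3R,5S,6S)-3,6-dibromo-2,5,7-trichloro-6-methylheptan-2-yl]-2,2-dimethyl-1,3-dioxolane (key-step product) | C[C@](Cl)([C@H](Br)C[C@H](Cl)[C@@](C)(Br)CCl)[C@@H]1COC(C)(C)O1 | intermediate
20 | (2S,3R,4R,6S,7S)-4,7-dibromo-3,6,8-trichloro-3,7-dimethyloctane-1,2-diol | C[C@](Cl)([C@H](Br)C[C@H](Cl)[C@@](C)(Br)CCl)[C@@H](O)CO | intermediate
21 | (2S,3R,4R,6S,7S)-4,7-dibromo-3,6,8-trichloro-2-hydroxy-3,7-dimethyloctyl 4-methylbenzenesulfonate | C[C@](Cl)([C@H](Br)C[C@H](Cl)[C@@](C)(Br)CCl)[C@@H](O)COS(=O)(=O)c1ccc(C)cc1 | intermediate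
22 | (S)-2-[(2R,3R,5S,6S)-3,6-dibromo-2,5,7-trichloro-6-methylheptan-2-yl]oxirane, i.e. (2S,3R,4R,6S,7S)-4,7-dibromo-3,6,8-trichloro-1,2-epoxy-3,7-dimethyloctane | C[C@](Cl)([C@H](Br)C[C@H](Cl)[C@@](C)(Br)CCl)[C@@H]1CO1 | target

**Step count and risks**

Total step count: 15. Longest linear sequence: 13 steps (1 → 2 → 3 → 4, then steps 6 to 15).

Steps most likely to fail:

1. Step 9 (proposed new method). Bromide may displace the primary triflate directly without chlorine migration. The chloronium ion may open to a free tertiary cation and lose the C7 configuration before capture. The developing cation may also be trapped by the remote C3=C4 alkene or lose a proton. Fallback, from 11 back to 14, by stepwise oxygen-based displacement. K2CO3 in MeOH at 0 °C lets the C8 alkoxide displace the tertiary C7 chloride (halohydrin closure, inversion at C7) to give (R)-4-{(2Z,5S)-5-chloro-5-[(S)-2-methyloxiran-2-yl]pent-2-en-2-yl}-2,2-dimethyl-1,3-dioxolane F1. LiCl and AcOH in THF open this oxirane at the primary C8 to give the tertiary alcohol (2S,3S,5Z)-1,3-dichloro-6-[(R)-2,2-dimethyl-1,3-dioxolan-4-yl]-2-methylhept-5-en-2-ol F2. Me3SiBr in CH2Cl2 at −40 °C then exchanges the tertiary hydroxyl for bromine. Ionisation at C7 should be assisted by a flanking chlorine, so bromide should return on the face that oxygen left (retention), which gives 14; a C7 epimer, if formed, would be removed by chromatography.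

2. Step 12 (key step). Chloride may open the bromonium ion at C4 and not at C3. The ion may collapse to an open cation with elimination. The C7 bromine may take part through a five-membered bromonium ion. Fallback, from 14 directly to 19, bypassing 15–18: interhalogen addition to the Z alkene with Bu4NBrCl2 in CH2Cl2 at −78 °C. Electrophilic bromine should add to the alkene face anti to the C2–O bond of the A(1,3)-locked dioxolane conformer, and chloride should then open the ion anti at the tertiary C3. This is substrate-controlled, not stereospecific from a bromohydrin, and makes no new compound (F0).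

3. Step 10. Face selectivity may be poor because the dioxirane has to override the inherent bias of the allylic dioxolane, and the inductively deactivated alkene may be epoxidised slowly. Fallback, from 14 back to 15, using the substrate's own bias. N-bromosuccinimide in aqueous acetone at 0 °C should form the bromonium ion anti to the C2–O bond, with water attacking the tertiary C3, to give (2R,3R,5S,6S)-3,6-dibromo-5,7-dichloro-2-[(S)-2,2-dimethyl-1,3-dioxolan-4-yl]-6-methylheptan-2-ol F3. K2CO3 in MeOH closes it with inversion at C4 to the same cis-epoxide 15. Any bromohydrin formed by water attack at C4 is 16 itself.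

Further compounds
F1 | step 9 | (R)-4-{(2Z,5S)-5-chloro-5-[(S)-2-methyloxiran-2-yl]pent-2-en-2-yl}-2,2-dimethyl-1,3-dioxolane | C/C(=C/C[C@H](Cl)[C@]1(C)CO1)[C@@H]2COC(C)(C)O2
F2 | step 9 | (2S,3S,5Z)-1,3-dichloro-6-[(R)-2,2-dimethyl-1,3-dioxolan-4-yl]-2-methylhept-5-en-2-ol | C/C(=C/C[C@H](Cl)[C@@](C)(O)CCl)[C@@H]1COC(C)(C)O1
F0 | step 12 | none | none
F3 | step 10 | (2R,3R,5S,6S)-3,6-dibromo-5,7-dichloro-2-[(S)-2,2-dimethyl-1,3-dioxolan-4-yl]-6-methylheptan-2-ol | C[C@](O)([C@H](Br)C[C@H](Cl)[C@@](C)(Br)CCl)[C@@H]1COC(C)(C)O1
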